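## Structural features

The target is (3S,4S,3'S,4'S)-7,8-didehydro-β,β-carotene-3,4,3',4'-tetrol. It is a C40 carotenoid in which two 2,6,6-trimethylcyclohexene rings (ring A, C1–C6; ring B, C1'–C6') are joined through C6 and C6' by the linear chain C7–C7', which carries methyl groups on C9, C13, C13' and C9'. The chain holds eight E double bonds and one triple bond, C7≡C8, next to ring A; together with C5=C6 and C5'=C6', everything from C5 to C5' is one conjugated system. Each ring carries two adjacent stereocentres, C3/C4 and C3'/C4', as a trans diol; all four are S, so the rings are identical, and the two pairs are too far apart to influence each other. The hydroxyls on C4 and C4' are allylic to the whole chromophore and ionise or eliminate with acid, and the polyene is sensitive to oxygen, light, acid and isomerising agents. The real difficulty is the dissymmetry: the halves differ only in the oxidation level of C7–C8 against C7'–C8', so any symmetric assembly gives statistical mixtures of compounds that differ by two hydrogens. A second difficulty is C9=C10, which stands next to the linear alkyne and has no steric bias for E, so it cannot be repaired by the final equilibration on which carotenoid syntheses usually rely. The key step exploits two features: ring A–C7≡C8 and ring B–C7'=C8' are the same C11 unit at two oxidation levels, and the single bonds C8–C9 (sp–sp2) and C8'–C9' (sp2–sp2) flank a heptaene C9–C9' that is symmetric in constitution.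

## Logic of the disconnections

**18 to 17.** The four O–H bonds on C3, C4, C3' and C4' are exchanged for O–Si bonds. The allylic C4–O and C4'–O bonds ionise easily once the chromophore is attached, and free hydroxyls would consume the hydride and base reagents of earlier steps. The skeleton is unchanged, but every earlier intermediate becomes aprotic and lipophilic. The forward step must be non-acidic, hence fluoride.

**17 to 15 + 5 + 7 (through 16).**
- Bonds cut: the single bonds C8–C9 and C8'–C9'.
- Reason: these are the only cuts at which the two ring-bearing pieces become derivatives of one compound, and at which the geometry of C9=C10 and C9'=C10' can be fixed in small molecules and carried over with retention.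
- Gain: a C40 problem with four stereocentres falls to one chiral C11 unit and one achiral C18 chain.
- Demand on the forward step: the two ends of 15 must react in a fixed order, each with one partner only.
- In one sentence: a one-pot Sonogashira/Suzuki–Miyaura sequence joins 5 and 7 to the two ends of 15. That sentence does not describe an olefination route.

**7 to 5 (through 6).** The C8'–I and C7'–H bonds are removed. This makes the partner for the alkene end a one-step derivative of the partner for the alkyne end, so only one chiral building block has to be made. The forward step must be a syn, terminal-selective hydrometalation followed by halogenolysis with retention.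

**5 to 4.** The C7≡C8 bond is cut back to the formyl carbon C7. A formyl group on C6 is present in the starting ring, so the hindered C6–C7 bond never has to be formed. The forward step must homologate a hindered, non-enolisable formyl group by one carbon.

**4 to 3.** Two O–Si bonds are cut. This is protection only; the forward step must not enolise the enal.

**3 to 2.** The C4–O bond to the incoming water is cut. An anti opening gives the trans relation by mechanism and relays C4 from C3. The forward step must attack C4 and not C3, since attack at C3 would give the enantiomer.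

**2 to 1.** Both epoxide C–O bonds are cut. One catalytic event sets C3 and C4 on a purchasable achiral ring that already holds C1–C7 and all three methyl groups. The forward step must pick C3=C4 over C5=C6 and one face of it.

**15 to 14 + 11.** The double bond C11'=C12' is cut. This places the boron terminus last, on a substrate that already holds the iodide, so the two termini are never equivalent. The forward step must be E-selective and must spare C–I and C–B.

**14 to 12 + 13.** The double bond C11=C12 is cut. 13 supplies C12–C12' with three E double bonds ready made. The forward step must stop after one of the two formyl groups has reacted.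

**12 to 11.** The C9–I bond is traced back to a C–B bond. Both chain-end reagents then come from one precursor with one geometry. The forward step must go with retention.

**11 to 10 to 9 to 8.** The C11–P bond, the C–Br bond, and then the C9–B and C10–H bonds are cut. What remains is a four-carbon alkynol. The hydroboration must be syn and must put boron on the carbon remote from oxygen, because this one addition defines both 9E and 9'E.

## Other disconnections considered

**Alternative 1:** This is the first route that comes to mind, C15 + C10 + C15.
- Cut: C11=C12 and C11'=C12'.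
- Forward key step: two successive Wittig condensations of 13, one with the acetylenic C15 phosphonium salt A1 and one with the olefinic C15 phosphonium salt A2.
- Grounds for preferring the chosen plan:
  - A1 and A2 each need their own chain extension from the ring, so two ring-to-chain sequences replace one alkyne.
  - Semi-stabilised ylides are expected to give E/Z mixtures at the new double bonds. The usual cure, equilibration of the finished polyene, would also act on C9=C10, where the neighbouring alkyne removes the steric preference for E.
  - Phosphonium salts of this type are normally made under strongly acidic conditions, which the allylic C4–O bond should not tolerate.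

**Alternative 2:** All four stereocentres are set as a group at the end.
- Cut: the C–H bonds on C3, C4, C3' and C4', leading back to the achiral tetraketone A3.
- Forward key step: asymmetric transfer hydrogenation with RuCl(p-cymene)[(S,S)-TsDPEN] at both C3 carbonyls to give the bis-ketol A4, then 1,2-reduction of both C4 carbonyls under substrate control.
- Grounds for preferring the chosen plan:
  - An achiral skeleton is attractive, but A3 still needs an unsymmetrical chain assembly, so the main difficulty is untouched.
  - Four reductions in two remote rings multiply every imperfection into C40 diastereomers that should be very hard to separate.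
  - The C4 carbonyl is a polyene-conjugated ketone of low electrophilicity, and its reduction has only the neighbouring carbinol as control element, with no mechanistic guarantee of trans.
  - In the accepted transition-state model the unsaturated substituent lies next to the arene ligand. That substituent is C4 for the C3 ketone and C5 for the C4 ketone, so one ligand enantiomer is expected to give 3S but 4R, the cis diol.

**Alternative 3:** C9 + C22 + C9.
- Cut: C6–C7 and C6'–C7'.
- Forward key step: double coupling of two equivalents of one ring enol triflate A5 with the C22 chain A6, which carries a terminal alkyne at C7 and a boronate at C7'.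
- Merit: one ring electrophile is used twice, and all the dissymmetry sits in an achiral chain.
- Grounds for preferring the chosen plan:
  - Both new bonds would be made at a fully substituted carbon flanked by the C1 gem-dimethyl group and the C5 methyl group. This is the slowest setting for oxidative addition and transmetalation, and it would be needed twice on a fragile octaene.
  - A5 needs enol triflation of a β-silyloxy ketone, which invites E1cB loss of the C4 oxygen.
  - A5 cannot come from 1, which already carries C7, so the ring synthesis would be longer.

Key step: step 12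

Assumption: carotenoid numbering (ring A C1–C6, chain C7–C15, primed numbers for the ring B half) is applied to all intermediates, and 1, 8 and 13 are taken to be purchasable in the geometry drawn.

## Steps

Step 1
Reactants: 1 safranal (2,6,6-trimethylcyclohexa-1,3-diene-1-carbaldehyde)
Product: 2 (1R,6S)-2,4,4-trimethyl-7-oxabicyclo[4.1.0]hept-2-ene-3-carbaldehyde (the 3S,4R epoxide in carotenoid numbering)
Conditions: aq NaOCl (pH 11.3 buffer), (R,R)-[N,N'-bis(3,5-di-tert-butylsalicylidene)cyclohexane-1,2-diaminato]MnCl (5 mol %), 4-phenylpyridine N-oxide (20 mol %), CH2Cl2, 0 °C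
Reagents that add atoms: sodium hypochlorite, [Na+].[O-]Cl
Why: Jacobsen–Katsuki epoxidation of a cyclic cis-disubstituted conjugated olefin: the electrophilic oxomanganese species takes C3=C4, the only disubstituted and the more electron-rich double bond, while C5=C6 is tetrasubstituted and deactivated by the formyl group. With C4 in the role of the benzylic carbon of indene or of a 2,2-dimethylchromene, side-on approach to the (R,R) complex should deliver oxygen to the face that gives C4 R and C3 S. Both stereocentres are set in this one event, and the ring forbids the bond rotation that leads to trans epoxides in open-chain cases.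

Step 2
Reactants: 2 (1R,6S)-2,4,4-trimethyl-7-oxabicyclo[4.1.0]hept-2-ene-3-carbaldehyde
Product: 3 (3S,4S)-3,4-dihydroxy-2,6,6-trimethylcyclohex-1-ene-1-carbaldehyde (trans diol)
Conditions: HClO4 (5 mol %), THF/H2O 3:1, 0 °C to rt
Reagents that add atoms: water, O
Why: Acid-catalysed anti opening of a γ,δ-epoxy enal: water attacks the protonated epoxide at the allylic carbon C4 in a loose SN2 transition state assisted by the C5=C6 π bond, whereas C3 has no such help and is screened by the axial methyl group on C1. C4 is inverted (R to S) and C3 keeps its C–O bond (S), so the trans relation follows from the mechanism. The formyl group destabilises a free cation at C4, which should suppress an SN1 course.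

Step 3
Reactants: 3 (3S,4S)-3,4-dihydroxy-2,6,6-trimethylcyclohex-1-ene-1-carbaldehyde
Product: 4 (3S,4S)-3,4-bis(tert-butyldimethylsilyloxy)-2,6,6-trimethylcyclohex-1-ene-1-carbaldehyde
Conditions: TBSOTf (2.5 equiv), 2,6-lutidine (4 equiv), CH2Cl2, −78 to 0 °C
Reagents that add atoms: tert-butyldimethylsilyl triflate, CC(C)(C)[Si](C)(C)OS(=O)(=O)C(F)(F)F
Why: Standard silylation of a hindered vicinal diol with a silyl triflate; no C–O bond is touched, so both centres are kept. 2,6-Lutidine is too weak and too hindered to enolise the enal through its γ-hydrogens at this temperature.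

Step 4
Reactants: 4 (3S,4S)-3,4-bis(tert-butyldimethylsilyloxy)-2,6,6-trimethylcyclohex-1-ene-1-carbaldehyde
Product: 5 (3S,4S)-3,4-bis(tert-butyldimethylsilyloxy)-1-ethynyl-2,6,6-trimethylcyclohex-1-ene (ring alkyne)
Conditions: Me3SiCHN2 (1.3 equiv), n-BuLi (1.25 equiv), THF, −78 °C; then 4, −78 °C to rt
Reagents that add atoms: (trimethylsilyl)diazomethane, C[Si](C)(C)C=[N+]=[N-]
Why: Colvin rearrangement: the lithiated diazo compound adds to the non-enolisable formyl group, Peterson-type loss of Me3SiOLi and then of N2 gives an alkylidene carbene, and a 1,2-hydrogen shift gives the terminal alkyne. The new carbon is C8; the silyl ethers and the remote stereocentres are inert to the short exposure to base at low temperature.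

Step 5
Reactants: 5 (3S,4S)-3,4-bis(tert-butyldimethylsilyloxy)-1-ethynyl-2,6,6-trimethylcyclohex-1-ene
Product: 7 (3S,4S)-3,4-bis(tert-butyldimethylsilyloxy)-1-[(E)-2-iodoethenyl]-2,6,6-trimethylcyclohex-1-ene, via alkenylzirconocene chloride 6 (not isolated)
Conditions: Cp2ZrHCl (1.3 equiv), THF, rt, dark; then I2 (1.2 equiv), THF, −78 to 0 °C
Reagents that add atoms: iodine, [I][I]
Why: Hydrozirconation is a syn addition that places zirconium on the unhindered terminal carbon, and iodinolysis of the C–Zr bond goes with retention, so only the E iodide should form. The tetrasubstituted ring double bond and the silyl ethers do not react with Cp2ZrHCl.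

Step 6
Reactants: 8 but-2-yn-1-ol
Product: 9 (Z)-3-(4,4,5,5-tetramethyl-1,3,2-dioxaborolan-2-yl)but-2-en-1-ol (boron trans to CH2OH)
Conditions: B2pin2 (1.1 equiv), CuCl (5 mol %), PCy3 (6 mol %), NaOt-Bu (15 mol %), MeOH (2 equiv), toluene, rt
Reagents that add atoms: bis(pinacolato)diboron, CC1(C)OB(OC1(C)C)B1OC(C)(C)C(C)(C)O1
Why: Copper-catalysed formal hydroboration: the copper boryl species adds syn across the alkyne and methanol protonates the C–Cu bond with retention. Boron goes to the carbon remote from the propargylic oxygen, because copper prefers the carbon next to the inductively withdrawing CH2O group. The syn addition puts boron trans to CH2OH, the geometry that later becomes 9E and 9'E.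

Step 7
Reactants: 9 (Z)-3-(4,4,5,5-tetramethyl-1,3,2-dioxaborolan-2-yl)but-2-en-1-ol
Product: 10 (Z)-2-(4-bromobut-2-en-2-yl)-4,4,5,5-tetramethyl-1,3,2-dioxaborolane
Conditions: CBr4 (1.2 equiv), PPh3 (1.25 equiv), CH2Cl2, 0 °C
Reagents that add atoms: carbon tetrabromide, BrC(Br)(Br)Br
Why: Appel reaction, SN2 at a primary allylic carbon under neutral conditions; the alkenylboronate and the double-bond geometry are not involved.

Step 8
Reactants: 10 (Z)-2-(4-bromobut-2-en-2-yl)-4,4,5,5-tetramethyl-1,3,2-dioxaborolane
Product: 11 diethyl [(Z)-3-(4,4,5,5-tetramethyl-1,3,2-dioxaborolan-2-yl)but-2-en-1-yl]phosphonate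
Conditions: P(OEt)3 (3 equiv, neat), 120 °C
Reagents that add atoms: triethyl phosphite, CCOP(OCC)OCC
Why: Michaelis–Arbuzov reaction of a primary allylic bromide; the pinacol boronate is thermally stable and has no reactive partner here.

Step 9
Reactants: 11 diethyl [(Z)-3-(4,4,5,5-tetramethyl-1,3,2-dioxaborolan-2-yl)but-2-en-1-yl]phosphonate
Product: 12 diethyl [(E)-3-iodobut-2-en-1-yl]phosphonate
Conditions: I2 (1.5 equiv), 3 M aq NaOH, THF, 0 °C, dark
Reagents that add atoms: iodine, [I][I]
Why: Base-promoted iododeboronation: hydroxide makes boron tetracoordinate and iodine replaces it at the same carbon with retention of the double-bond geometry. One precursor thus gives both chain-end reagents with the same geometry.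

Step 10
Reactants: 12 diethyl [(E)-3-iodobut-2-en-1-yl]phosphonate; 13 (2E,4E,6E)-2,7-dimethylocta-2,4,6-trienedial
Product: 14 (2E,4E,6E,8E,10E)-11-iodo-2,7-dimethyldodeca-2,4,6,8,10-pentaenal
Conditions: 12, NaHMDS (1.0 equiv), THF, −78 °C; added to 13 (3 equiv), THF, −78 to 0 °C, dark
Reagents that add atoms: none
Why: Horner–Wadsworth–Emmons olefination with an allylic phosphonate, which is E-selective with unhindered enals. Inverse addition to an excess of 13, and the lower electrophilicity of the formyl group in the longer pentaenal, should hold the reaction at mono-olefination; unchanged 13 is recovered.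

Step 11
Reactants: 14 (2E,4E,6E,8E,10E)-11-iodo-2,7-dimethyldodeca-2,4,6,8,10-pentaenal; 11 diethyl [(Z)-3-(4,4,5,5-tetramethyl-1,3,2-dioxaborolan-2-yl)but-2-en-1-yl]phosphonate
Product: 15 2-[(2Z,4E,6E,8E,10E,12E,14E)-15-iodo-6,11-dimethylhexadeca-2,4,6,8,10,12,14-heptaen-2-yl]-4,4,5,5-tetramethyl-1,3,2-dioxaborolane (all-trans chain; 2Z only because boron ranks below carbon)
Conditions: 11 (1.2 equiv), NaHMDS (1.15 equiv), THF, −78 °C; then 14, −78 to 0 °C, dark
Reagents that add atoms: none
Why: Second Horner–Wadsworth–Emmons olefination, E-selective as in step 10; the amide base is consumed before 14 is added, so the C–I bond meets only the stabilised carbanion. Pinacol boronates should survive phosphonate carbanions at low temperature, since complexation at boron is reversible and only attack through the α-carbon leads on to product.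

Step 12
Reactants: 15 iodo heptaenyl boronate (C9–C9' chain); 5 ring alkyne; 7 ring (E)-iodoethenyl compound
Product: 17 (3S,4S,3'S,4'S)-3,4,3',4'-tetrakis(tert-butyldimethylsilyloxy)-7,8-didehydro-β,β-carotene, via C29 enyne boronate 16 (not isolated)
Conditions: 15, 5 (0.98 equiv), Pd(PPh3)4 (5 mol %), CuI (10 mol %), i-Pr2NH (3 equiv), dry degassed THF, 23 °C, dark; then 7 (1.1 equiv), Pd(OAc)2 (5 mol %), SPhos (10 mol %), 1 M aq NaOH (4 equiv), 23 to 35 °C
Reagents that add atoms: none
Why: Zerovalent palladium inserts into the C9–I bond of 15, the copper acetylide formed from 5, CuI and the amine transmetalates, and reductive elimination forms C8–C9 to give 16; after 7 and aqueous NaOH are added, palladium inserts into the C8'–I bond of 7, the hydroxyboronate of 16 transmetalates, and reductive elimination forms C8'–C9'. The closest known reaction types are the Sonogashira coupling of 1-ethynylcyclohexenes with 2-iodoalk-2-enes and the Suzuki–Miyaura coupling of dienyl iodides with polyenylboronates, run in sequence on a haloalkenylboron linchpin. No ring is closed and no sp3 stereocentre is made: C3, C4, C3' and C4' arrive intact in 5 and 7, far from the reacting carbons. The stereochemical content of the step is the geometry of C9=C10, C9'=C10' and C7'=C8', which is fixed in 15 and 7 and carried over because oxidative addition, transmetalation and reductive elimination at sp2 carbon all go with retention; this matters most for C9=C10, which could not be repaired by equilibration next to the alkyne. The selectivity needed is one of order: the iodide end of 15 must react only with 5 and the boron end only with 7. The substrate itself secures it, since a pinacol boronate does not transmetalate until an oxygen base makes it tetracoordinate, so in dry amine only the C–I end is live, and once 15 is consumed the only C–I bond left in the flask is that of 7. Alkyne 5 is used in slight deficit so that no free alkyne is left to compete for 7. One operation thus forms both ring-to-chain bonds, places the triple bond at one end only without any statistical event, and brings in all four stereocentres.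

Step 13
Reactants: 17 (3S,4S,3'S,4'S)-3,4,3',4'-tetrakis(tert-butyldimethylsilyloxy)-7,8-didehydro-β,β-carotene
Product: 18 (3S,4S,3'S,4'S)-7,8-didehydro-β,β-carotene-3,4,3',4'-tetrol (CNP0343957.1)
Conditions: TBAF (8 equiv), THF, 0 °C to rt, argon, dark
Reagents that add atoms: none
Why: Fluoride attacks silicon and not carbon, so the four C–O bonds and their configurations are untouched. The medium is basic, which the allylic carbinols at C4 and C4' and the polyene should tolerate, whereas acid would ionise them.

## Compound list

1 | safranal (2,6,6-trimethylcyclohexa-1,3-diene-1-carbaldehyde) | CC1=C(C=O)C(C)(C)CC=C1 | starting material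
2 | (1R,6S)-2,4,4-trimethyl-7-oxabicyclo[4.1.0]hept-2-ene-3-carbaldehyde | CC1=C(C=O)C(C)(C)C[C@@H]2O[C@H]12 | intermediate
3 | (3S,4S)-3,4-dihydroxy-2,6,6-trimethylcyclohex-1-ene-1-carbaldehyde | CC1=C(C=O)C(C)(C)C[C@H](O)[C@H]1O | intermediate
4 | (3S,4S)-3,4-bis(tert-butyldimethylsilyloxy)-2,6,6-trimethylcyclohex-1-ene-1-carbaldehyde | CC1=C(C=O)C(C)(C)C[C@H](O[Si](C)(C)C(C)(C)C)[C@H]1O[Si](C)(C)C(C)(C)C | intermediate
5 | (3S,4S)-3,4-bis(tert-butyldimethylsilyloxy)-1-ethynyl-2,6,6-trimethylcyclohex-1-ene | CC1=C(C#C)C(C)(C)C[C@H](O[Si](C)(C)C(C)(C)C)[C@H]1O[Si](C)(C)C(C)(C)C | intermediate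
6 | (E)-alkenylzirconocene chloride from 5 (cyclopentadienyl rings drawn σ-bonded) | CC1=C(/C=C/[Zr](Cl)(C2C=CC=C2)C3C=CC=C3)C(C)(C)C[C@H](O[Si](C)(C)C(C)(C)C)[C@H]1O[Si](C)(C)C(C)(C)C | intermediate
7 | (3S,4S)-3,4-bis(tert-butyldimethylsilyloxy)-1-[(E)-2-iodoethenyl]-2,6,6-trimethylcyclohex-1-ene | CC1=C(/C=C/I)C(C)(C)C[C@H](O[Si](C)(C)C(C)(C)C)[C@H]1O[Si](C)(C)C(C)(C)C | intermediate
8 | but-2-yn-1-ol | CC#CCO | starting material
9 | (Z)-3-(4,4,5,5-tetramethyl-1,3,2-dioxaborolan-2-yl)but-2-en-1-ol | CC1(C)OB(OC1(C)C)/C(C)=C/CO | intermediate
10 | (Z)-2-(4-bromobut-2-en-2-yl)-4,4,5,5-tetramethyl-1,3,2-dioxaborolane | CC1(C)OB(OC1(C)C)/C(C)=C/CBr | intermediate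
11 | diethyl [(Z)-3-(4,4,5,5-tetramethyl-1,3,2-dioxaborolan-2-yl)but-2-en-1-yl]phosphonate | CCOP(=O)(OCC)C/C=C(C)/B1OC(C)(C)C(C)(C)O1 | intermediate
12 | diethyl [(E)-3-iodobut-2-en-1-yl]phosphonate | CCOP(=O)(OCC)C/C=C(C)/I | intermediate
13 | (2E,4E,6E)-2,7-dimethylocta-2,4,6-trienedial | O=C/C(C)=C/C=C/C=C(C)/C=O | starting material
14 | (2E,4E,6E,8E,10E)-11-iodo-2,7-dimethyldodeca-2,4,6,8,10-pentaenal | I/C(C)=C/C=C/C(C)=C/C=C/C=C(C)/C=O | intermediate
15 | 2-[(2Z,4E,6E,8E,10E,12E,14E)-15-iodo-6,11-dimethylhexadeca-2,4,6,8,10,12,14-heptaen-2-yl]-4,4,5,5-tetramethyl-1,3,2-dioxaborolane | I/C(C)=C/C=C/C(C)=C/C=C/C=C(C)/C=C/C=C(C)/B1OC(C)(C)C(C)(C)O1 | intermediate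
16 | C29 enyne boronate (ring A with 3S,4S silyl ethers, C7≡C8, all-trans chain C9–C9', pinacol boronate on C9') | CC1=C(C#C/C(C)=C/C=C/C(C)=C/C=C/C=C(C)/C=C/C=C(C)/B2OC(C)(C)C(C)(C)O2)C(C)(C)C[C@H](O[Si](C)(C)C(C)(C)C)[C@H]1O[Si](C)(C)C(C)(C)C | intermediate
17 | (3S,4S,3'S,4'S)-3,4,3',4'-tetrakis(tert-butyldimethylsilyloxy)-7,8-didehydro-β,β-carotene | CC1=C(C#C/C(C)=C/C=C/C(C)=C/C=C/C=C(C)/C=C/C=C(C)/C=C/C2=C(C)[C@H](O[Si](C)(C)C(C)(C)C)[C@@H](O[Si](C)(C)C(C)(C)C)CC2(C)C)C(C)(C)C[C@H](O[Si](C)(C)C(C)(C)C)[C@H]1O[Si](C)(C)C(C)(C)C | intermediate
18 | (3S,4S,3'S,4'S)-7,8-didehydro-β,β-carotene-3,4,3',4'-tetrol | CC1=C(C#C/C(C)=C/C=C/C(C)=C/C=C/C=C(C)/C=C/C=C(C)/C=C/C2=C(C)[C@H](O)[C@@H](O)CC2(C)C)C(C)(C)C[C@H](O)[C@H]1O | target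

## Step count and least certain steps

Total step count: 13. Longest linear sequence: 8 steps (steps 6 to 13, from 8 to 18). The ring branch needs 7 steps (steps 1 to 5, then 12 and 13).

**Step 12 (key step).**
- Risk in the first stage: the order of events may be lost. Adventitious water or hydroxide could activate the boron end of 15 and let 15 couple with itself.
- Risk in the second stage: protodeboronation of the long polyenylboronate may outrun a transmetalation that is slowed by the methyl group on C9'. Both risks arise because the boron sits on an extended, electron-rich π system.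
- Fallback: the bifunctional heptaene is given up and the chain is closed by olefination. The fallback sets out from 14, 5, 7 and 11 and comes back at 17.
  - Sonogashira coupling of 5 with 14 (Pd(PPh3)4, CuI, i-Pr2NH) gives the C25 enyne aldehyde F1.
  - Suzuki–Miyaura coupling of 7 with 11 (Pd(OAc)2, SPhos, aq NaOH) gives the C15 dienyl phosphonate F2.
  - Horner–Wadsworth–Emmons reaction of F2 with F1 (NaHMDS, THF) forms C11'=C12' and gives 17.
  - Each palladium step then acts on a monofunctional partner, and C9=C10 is still set by retention.

**Step 1.**
- Risk: facial selectivity may be poor, because the methyl group on C5 sits next to the reacting C4, where the model olefins carry only a hydrogen. Turnover may be slow because the diene is deactivated by the formyl group, and hypochlorite may oxidise the formyl group in competition. Should the facial sense be opposite to the model, the enantiomeric ligand serves.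
- Fallback: catalytic face selection is replaced by resolution. The fallback sets out from 1 and comes back at 3.
  - Epoxidation of 1 with mCPBA gives the racemic epoxide F3.
  - Hydrolysis as in step 2 gives the racemic trans diol F4.
  - A lipase (lipase B from Candida antarctica or a Burkholderia cepacia lipase, vinyl acetate, MTBE), chosen by screening for the enantiomer it acylates, converts the (3R,4R) enantiomer into the monoacetate F5 at the less hindered hydroxyl on carotenoid C3.
  - Compound 3 stays unchanged and is separated by chromatography.

**Step 2.**
- Risk: water may attack C3 instead of C4. This would give the mirror-image diol and erode the enantiomeric purity without any separable by-product. Partial ionisation at C4 could also break the anti course.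
- Fallback: the regiochemical question becomes one of constitution, and C4 is set by reduction instead of substitution. The fallback sets out from 2 and comes back at 5.
  - Colvin homologation of 2 as in step 4 gives the epoxy enyne F6.
  - Acid-promoted opening by DMSO, followed by amine-induced collapse of the alkoxysulfonium salt (Kornblum-type oxidation), gives the ketol F7. C3 still holds its original C–O bond, and any attack at C3 now leads to a constitutional isomer that can be removed.
  - Hydroxyl-directed reduction with Me4NBH(OAc)3 in MeCN/AcOH, which binds to the C3 oxygen and delivers hydride to C4 from the same face, gives the trans diol F8.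
  - Silylation as in step 3 gives 5.

**Step 10.**
- Risk: the carbanion of 12 may break down by loss of iodide from its γ-carbon (a carbenoid-type elimination) or by dehydroiodination with the amide base. The remaining formyl group may also undergo a second olefination.
- Fallback: the C–I bond is installed after the olefination, so no iodine-bearing carbanion is needed. The fallback sets out from 11 and 13 and comes back at 14.
  - Horner–Wadsworth–Emmons reaction of 11 with an excess of 13 gives the boryl pentaenal F9.
  - Iododeboronation with retention (N-iodosuccinimide, or the conditions of step 9 with short contact time) gives 14.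
  - Step 9 and compound 12 then drop out, and the step count is unchanged.

## Further compounds

F1 | step 12 | C25 enyne aldehyde (ring A with 3S,4S silyl ethers, C7≡C8, chain C9–C12', formyl at C12') | CC1=C(C#C/C(C)=C/C=C/C(C)=C/C=C/C=C(C)/C=O)C(C)(C)C[C@H](O[Si](C)(C)C(C)(C)C)[C@H]1O[Si](C)(C)C(C)(C)C
F2 | step 12 | diethyl {(2E,4E)-5-[(3S,4S)-3,4-bis(tert-butyldimethylsilyloxy)-2,6,6-trimethylcyclohex-1-en-1-yl]-3-methylpenta-2,4-dien-1-yl}phosphonate | CCOP(=O)(OCC)C/C=C(C)/C=C/C1=C(C)[C@H](O[Si](C)(C)C(C)(C)C)[C@@H](O[Si](C)(C)C(C)(C)C)CC1(C)C
F3 | step 1 | rac-(1R*,6S*)-2,4,4-trimethyl-7-oxabicyclo[4.1.0]hept-2-ene-3-carbaldehyde (racemate, one enantiomer drawn) | CC1=C(C=O)C(C)(C)C[C@@H]2O[C@H]12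
F4 | step 1 | rac-(3S*,4S*)-3,4-dihydroxy-2,6,6-trimethylcyclohex-1-ene-1-carbaldehyde (racemate, one enantiomer drawn) | CC1=C(C=O)C(C)(C)C[C@H](O)[C@H]1O
F5 | step 1 | (3R,4R)-4-acetoxy-3-hydroxy-2,6,6-trimethylcyclohex-1-ene-1-carbaldehyde | CC1=C(C=O)C(C)(C)C[C@@H](OC(C)=O)[C@@H]1O
F6 | step 2 | (1R,6S)-3-ethynyl-2,4,4-trimethyl-7-oxabicyclo[4.1.0]hept-2-ene | CC1=C(C#C)C(C)(C)C[C@@H]2O[C@H]12
F7 | step 2 | (S)-3-ethynyl-6-hydroxy-2,4,4-trimethylcyclohex-2-en-1-one | CC1=C(C#C)C(C)(C)C[C@H](O)C1=O
F8 | step 2 | (1S,2S)-4-ethynyl-3,5,5-trimethylcyclohex-3-ene-1,2-diol | CC1=C(C#C)C(C)(C)C[C@H](O)[C@H]1O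
F9 | step 10 | (2E,4E,6E,8E,10Z)-2,7-dimethyl-11-(4,4,5,5-tetramethyl-1,3,2-dioxaborolan-2-yl)dodeca-2,4,6,8,10-pentaenal | CC1(C)OB(OC1(C)C)/C(C)=C/C=C/C(C)=C/C=C/C=C(C)/C=O
A1 | alternative 1 | {(E)-5-[(3S,4S)-3,4-bis(tert-butyldimethylsilyloxy)-2,6,6-trimethylcyclohex-1-en-1-yl]-3-methylpent-2-en-4-yn-1-yl}triphenylphosphonium bromide | CC1=C(C#C/C(C)=C/C[P+](c2ccccc2)(c3ccccc3)c4ccccc4)C(C)(C)C[C@H](O[Si](C)(C)C(C)(C)C)[C@H]1O[Si](C)(C)C(C)(C)C.[Br-]
A2 | alternative 1 | {(2E,4E)-5-[(3S,4S)-3,4-bis(tert-butyldimethylsilyloxy)-2,6,6-trimethylcyclohex-1-en-1-yl]-3-methylpenta-2,4-dien-1-yl}triphenylphosphonium bromide | CC1=C(/C=C/C(C)=C/C[P+](c2ccccc2)(c3ccccc3)c4ccccc4)C(C)(C)C[C@H](O[Si](C)(C)C(C)(C)C)[C@H]1O[Si](C)(C)C(C)(C)C.[Br-]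
A3 | alternative 2 | 7,8-didehydro-β,β-carotene-3,4,3',4'-tetrone (drawn in the tetraketo form) | CC1=C(C#C/C(C)=C/C=C/C(C)=C/C=C/C=C(C)/C=C/C=C(C)/C=C/C2=C(C)C(=O)C(=O)CC2(C)C)C(C)(C)CC(=O)C1=O
A4 | alternative 2 | (3S,3'S)-3,3'-dihydroxy-7,8-didehydro-β,β-carotene-4,4'-dione | CC1=C(C#C/C(C)=C/C=C/C(C)=C/C=C/C=C(C)/C=C/C=C(C)/C=C/C2=C(C)C(=O)[C@@H](O)CC2(C)C)C(C)(C)C[C@H](O)C1=O
A5 | alternative 3 | (3S,4S)-3,4-bis(tert-butyldimethylsilyloxy)-2,6,6-trimethylcyclohex-1-en-1-yl triflate | CC1=C(OS(=O)(=O)C(F)(F)F)C(C)(C)C[C@H](O[Si](C)(C)C(C)(C)C)[C@H]1O[Si](C)(C)C(C)(C)C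
A6 | alternative 3 | all-trans C22 chain C7–C7' with terminal alkyne at C7 and pinacol boronate at C7' | C#C/C(C)=C/C=C/C(C)=C/C=C/C=C(C)/C=C/C=C(C)/C=C/B1OC(C)(C)C(C)(C)O1
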